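**Plan** (prostanoid numbering: ester carbon C1, ring C8–C12, C12 quaternary, ω‑chain C13–C20)

- The retrosynthesis first cuts C10–C11 and C8–C9 of the 2‑bromocyclopent‑2‑enone ring. This releases a bromo(phosphono)acetyl C9–C10 unit and an acyclic C11–C12–C8 piece with a formyl group at C11 and a tributylstannyl group at C8.
- The enabling feature is that ketone C9 lies between the exocyclic alkenyl carbon C8, which can hold a metal with fixed geometry, and the C10=C11 bond, whose C11 sits on the non‑enolisable quaternary C12. One acylation–olefination sequence in one flask therefore closes ring C8–C12 and makes the bromoenone and the cross‑conjugated dienone.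
- Further cuts are C6–C7 (Sonogashira), H/Sn across C7≡C8, the alkyne from a CH2OH arm (C8), and C13–C14 by epoxide opening.
- Forward, the chain is assembled acyclic and the only ring arises in the last step. The PMB ether is the single protecting group and is removed before that step.
- C12 comes from a Sharpless epoxidation (D‑tartrate), 14Z from Lindlar reduction, 5E from hydrozirconation, and 7Z from a hydroxyl‑directed trans‑hydrostannation carried through the coupling with retention.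

Key step: step 15

Assumption: ethyl bromo(diethoxyphosphoryl)acetate (19) and methyl hex‑5‑ynoate (11) are taken as catalogue compounds.

**Route**

Step 1
Reactants: 1 2‑methylidenepropane‑1,3‑diol
Product: 2 2‑{[(4‑methoxyphenyl)methoxy]methyl}prop‑2‑en‑1‑ol
Conditions: NaH (1.0 equiv), THF/DMF, 0 °C; PMBCl, Bu4NI (cat.), 0 °C → rt
Reagents that add atoms: 4‑methoxybenzyl chloride, COc1ccc(CCl)cc1
Why: Williamson etherification of a symmetric diol with one equivalent of base should give the mono‑ether, separable from diol and bis‑ether.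

Step 2
Reactants: 2 2‑{[(4‑methoxyphenyl)methoxy]methyl}prop‑2‑en‑1‑ol
Product: 3 [(2R)‑2‑{[(4‑methoxyphenyl)methoxy]methyl}oxiran‑2‑yl]methanol
Conditions: Ti(OiPr)4 (10 mol %), D‑(−)‑diisopropyl tartrate (12 mol %), t‑BuOOH (2 equiv, decane), 4 Å MS, CH2Cl2, −20 °C
Reagents that add atoms: tert‑butyl hydroperoxide, CC(C)(C)OO
Why: Katsuki–Sharpless asymmetric epoxidation of a 2‑substituted allylic alcohol, in which the D‑tartrate should deliver oxygen to the same face that converts 2‑methylprop‑2‑en‑1‑ol into (R)‑2‑methylglycidol, which sets the future C12.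

Step 3
Reactants: 3 [(2R)‑2‑{[(4‑methoxyphenyl)methoxy]methyl}oxiran‑2‑yl]methanol; 4 hept‑1‑yne
Product: 7 (2S)‑2‑{[(4‑methoxyphenyl)methoxy]methyl}dec‑4‑yne‑1,2‑diol, via lithium hept‑1‑yn‑1‑ide 5 (not isolated), via diethyl(hept‑1‑yn‑1‑yl)aluminium 6 (not isolated)
Conditions: 4, n‑BuLi, toluene, 0 °C; Et2AlCl, 0 °C; then 3, 0 °C → rt; aqueous Rochelle salt
Reagents that add atoms: none
Why: Alkynylalane opening of a 2,3‑epoxy alcohol should occur by SN2 attack at the unsubstituted epoxide CH2, so the quaternary stereocentre is not touched.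

Step 4
Reactants: 7 (2S)‑2‑{[(4‑methoxyphenyl)methoxy]methyl}dec‑4‑yne‑1,2‑diol
Product: 8 (2S,4Z)‑2‑{[(4‑methoxyphenyl)methoxy]methyl}dec‑4‑ene‑1,2‑diol
Conditions: H2 (1 atm), Pd on CaCO3 poisoned with Pb(OAc)2, quinoline, EtOAc, rt
Reagents that add atoms: none
Why: Lindlar semihydrogenation adds hydrogen syn and should give the (Z)‑alkene that becomes C14=C15.

Step 5
Reactants: 8 (2S,4Z)‑2‑{[(4‑methoxyphenyl)methoxy]methyl}dec‑4‑ene‑1,2‑diol
Product: 9 (2R,4Z)‑2‑hydroxy‑2‑{[(4‑methoxyphenyl)methoxy]methyl}dec‑4‑enal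
Conditions: SO3·pyridine, DMSO, i‑Pr2NEt, CH2Cl2, 0 °C
Reagents that add atoms: none
Why: Parikh–Doering oxidation should convert only the primary alcohol, since the tertiary one cannot be oxidised and this reagent does not cleave glycols.

Step 6
Reactants: 9 (2R,4Z)‑2‑hydroxy‑2‑{[(4‑methoxyphenyl)methoxy]methyl}dec‑4‑enal
Product: 10 (3S,5Z)‑3‑{[(4‑methoxyphenyl)methoxy]methyl}undec‑5‑en‑1‑yn‑3‑ol
Conditions: dimethyl (1‑diazo‑2‑oxopropyl)phosphonate, K2CO3, MeOH, 0 °C → rt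
Reagents that add atoms: dimethyl (1‑diazo‑2‑oxopropyl)phosphonate, COP(=O)(OC)C(=[N+]=[N-])C(C)=O
Why: Ohira–Bestmann (Seyferth–Gilbert) homologation should turn the aldehyde into the terminal alkyne (C8≡C7), and the α‑carbon is quaternary so it cannot epimerise.

Step 7
Reactants: 11 methyl hex‑5‑ynoate
Product: 13 methyl (5E)‑6‑iodohex‑5‑enoate, via alkenylzirconocene chloride 12 (not isolated)
Conditions: Cp2Zr(H)Cl, THF, rt; I2, 0 °C
Reagents that add atoms: iodine, II
Why: Hydrozirconation is a syn, terminal‑selective addition, and iodinolysis with retention should give the (E)‑alkenyl iodide that becomes C5=C6.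

Step 8
Reactants: 10 (3S,5Z)‑3‑{[(4‑methoxyphenyl)methoxy]methyl}undec‑5‑en‑1‑yn‑3‑ol; 13 methyl (5E)‑6‑iodohex‑5‑enoate
Product: 14 methyl (5E,9S,11Z)‑9‑hydroxy‑9‑{[(4‑methoxyphenyl)methoxy]methyl}heptadeca‑5,11‑dien‑7‑ynoate
Conditions: PdCl2(PPh3)2 (3 mol %), CuI (6 mol %), Et3N, THF, rt
Reagents that add atoms: none
Why: Sonogashira coupling should join C6 to C7 with retention of the (E)‑alkene and tolerates the free tertiary alcohol.

Step 9
Reactants: 14 methyl (5E,9S,11Z)‑9‑hydroxy‑9‑{[(4‑methoxyphenyl)methoxy]methyl}heptadeca‑5,11‑dien‑7‑ynoate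
Product: 15 methyl (5E,7Z,9R,11Z)‑9‑hydroxy‑9‑{[(4‑methoxyphenyl)methoxy]methyl}‑8‑(tributylstannyl)heptadeca‑5,7,11‑trienoate
Conditions: Bu3SnH (1.15 equiv), [Cp*RuCl]4 (2.5 mol %), CH2Cl2, rt
Reagents that add atoms: tributyltin hydride, CCCC[SnH](CCCC)CCCC
Why: Hydroxyl‑directed ruthenium‑catalysed trans‑hydrostannation should place tin on the alkyne carbon next to the carbinol (C8) and hydrogen anti on C7, so tin ends cis to the C6 vinyl group, which is the future 7Z geometry.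

Step 10
Reactants: 15 methyl (5E,7Z,9R,11Z)‑9‑hydroxy‑9‑{[(4‑methoxyphenyl)methoxy]methyl}‑8‑(tributylstannyl)heptadeca‑5,7,11‑trienoate
Product: 16 methyl (5E,7Z,9R,11Z)‑9‑acetoxy‑9‑{[(4‑methoxyphenyl)methoxy]methyl}‑8‑(tributylstannyl)heptadeca‑5,7,11‑trienoate
Conditions: Ac2O, DMAP, Et3N, CH2Cl2, rt → 40 °C
Reagents that add atoms: acetic anhydride, CC(=O)OC(C)=O
Why: DMAP‑catalysed acylation should acetylate the tertiary alcohol once its directing role is over, and the alkenylstannane is inert to these conditions.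

Step 11
Reactants: 16 methyl (5E,7Z,9R,11Z)‑9‑acetoxy‑9‑{[(4‑methoxyphenyl)methoxy]methyl}‑8‑(tributylstannyl)heptadeca‑5,7,11‑trienoate
Product: 17 methyl (5E,7Z,9R,11Z)‑9‑acetoxy‑9‑(hydroxymethyl)‑8‑(tributylstannyl)heptadeca‑5,7,11‑trienoate
Conditions: DDQ, CH2Cl2/pH 7 phosphate buffer, 0 °C; crude product used at once
Reagents that add atoms: none
Why: Oxidative cleavage of the PMB ether under neutral conditions should spare the acid‑sensitive dienylstannane, the acetate and the methyl ester.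

Step 12
Reactants: 17 methyl (5E,7Z,9R,11Z)‑9‑acetoxy‑9‑(hydroxymethyl)‑8‑(tributylstannyl)heptadeca‑5,7,11‑trienoate
Product: 18 methyl (5E,7Z,9R,11Z)‑9‑acetoxy‑9‑formyl‑8‑(tributylstannyl)heptadeca‑5,7,11‑trienoate
Conditions: Dess–Martin periodinane, pyridine, CH2Cl2, 0 °C → rt
Reagents that add atoms: none
Why: Dess–Martin oxidation should give the non‑enolisable α‑acetoxy aldehyde (C11), and immediate oxidation leaves no free hydroxyl for acetyl migration.

Step 13
Reactants: 19 ethyl bromo(diethoxyphosphoryl)acetate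
Product: 20 bromo(diethoxyphosphoryl)acetic acid
Conditions: LiOH·H2O (1.05 equiv), THF/H2O, 0 °C; aqueous HCl to pH 2
Reagents that add atoms: lithium hydroxide, [Li+].[OH-]
Why: Saponification should cleave the carboxylic ethyl ester in preference to the phosphonate esters, as is known for the 2‑fluoro analogue.

Step 14
Reactants: 20 bromo(diethoxyphosphoryl)acetic acid
Product: 21 bromo(diethoxyphosphoryl)acetyl chloride
Conditions: (COCl)2, DMF (cat.), CH2Cl2, 0 °C → rt; volatiles removed, used crude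
Reagents that add atoms: oxalyl chloride, O=C(Cl)C(Cl)=O
Why: Vilsmeier‑type activation should give the acid chloride under base‑free conditions, which avoids ketene formation at the acidic CHBr position.

Step 15
Reactants: 18 methyl (5E,7Z,9R,11Z)‑9‑acetoxy‑9‑formyl‑8‑(tributylstannyl)heptadeca‑5,7,11‑trienoate; 21 bromo(diethoxyphosphoryl)acetyl chloride
Product: 23 methyl (5E,7Z,12R,14Z)‑12‑acetoxy‑10‑bromo‑9‑oxoprosta‑5,7,10,14‑tetraen‑1‑oate (target), via bromo ketophosphonate 22 (not isolated)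
Conditions: Pd2(dba)3 (5 mol %), P(2‑furyl)3 (20 mol %), CuI (10 mol %), THF, rt → 45 °C; then LiCl, i‑Pr2NEt, MeCN, 0 °C → rt, same flask
Reagents that add atoms: none
Why: Zerovalent palladium should insert into the acyl chloride, the alkenyl group should pass from tin via copper to palladium, and reductive elimination with retention at C8 should give ketophosphonate 22 (bond C8–C9); LiCl and the amine then deprotonate the doubly activated CHBr carbon, which attacks the C11 formyl group and loses diethyl phosphate to form C10=C11. The closest known reaction types are the Migita–Stille ketone synthesis from acid chlorides and alkenylstannanes and the Masamune–Roush intramolecular Horner–Wadsworth–Emmons closure of keto‑phosphonates with a 1,4‑related carbonyl to cyclopentenones. The five‑membered ring C8–C12 closes by 5‑exo‑trig attack of the phosphonate carbanion C10 on the aldehyde (enolendo with respect to the C9 ketone, as in 1,4‑dicarbonyl cyclopentenone annulations), and the ring forces the cis arrangement in the new alkene. No stereocentre is formed: C12 has no α‑hydrogen and is not involved, the C7=C8 geometry set in step 9 is carried over by retention, and the transient CHBr centre is destroyed. The step needs acylation at C8 only, olefination at C11 only and retention of bromine; these are secured by the single C–Sn bond, the much faster insertion of palladium into the acyl chloride than into the C–Br bond or the hindered allylic acetate, the single aldehyde, and phosphate elimination outrunning epoxide closure. The mild amine base should leave the acetate, the methyl ester and the (7Z)‑dienone untouched.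

**Compound list**

1 | 2‑methylidenepropane‑1,3‑diol | C=C(CO)CO | starting material
2 | 2‑{[(4‑methoxyphenyl)methoxy]methyl}prop‑2‑en‑1‑ol | C=C(CO)COCc1ccc(OC)cc1 | intermediate
3 | [(2R)‑2‑{[(4‑methoxyphenyl)methoxy]methyl}oxiran‑2‑yl]methanol | C1[C@@](CO)(O1)COCc2ccc(OC)cc2 | intermediate
4 | hept‑1‑yne | CCCCCC#C | starting material
5 | lithium hept‑1‑yn‑1‑ide | [Li]C#CCCCCC | intermediate
6 | diethyl(hept‑1‑yn‑1‑yl)aluminium | CC[Al](CC)C#CCCCCC | intermediate
7 | (2S)‑2‑{[(4‑methoxyphenyl)methoxy]methyl}dec‑4‑yne‑1,2‑diol | CCCCCC#CC[C@@](CO)(O)COCc1ccc(OC)cc1 | intermediate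
8 | (2S,4Z)‑2‑{[(4‑methoxyphenyl)methoxy]methyl}dec‑4‑ene‑1,2‑diol | CCCCC/C=C\C[C@@](CO)(O)COCc1ccc(OC)cc1 | intermediate
9 | (2R,4Z)‑2‑hydroxy‑2‑{[(4‑methoxyphenyl)methoxy]methyl}dec‑4‑enal | CCCCC/C=C\C[C@@](C=O)(O)COCc1ccc(OC)cc1 | intermediate
10 | (3S,5Z)‑3‑{[(4‑methoxyphenyl)methoxy]methyl}undec‑5‑en‑1‑yn‑3‑ol | CCCCC/C=C\C[C@@](C#C)(O)COCc1ccc(OC)cc1 | intermediate
11 | methyl hex‑5‑ynoate | COC(=O)CCCC#C | starting material
12 | methyl (5E)‑6‑[chlorobis(cyclopentadienyl)zirconio]hex‑5‑enoate (cyclopentadienyl rings drawn σ‑bonded) | COC(=O)CCC/C=C/[Zr](Cl)(C1C=CC=C1)C1C=CC=C1 | intermediate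
13 | methyl (5E)‑6‑iodohex‑5‑enoate | COC(=O)CCC/C=C/I | intermediate
14 | methyl (5E,9S,11Z)‑9‑hydroxy‑9‑{[(4‑methoxyphenyl)methoxy]methyl}heptadeca‑5,11‑dien‑7‑ynoate | CCCCC/C=C\C[C@@](C#C/C=C/CCCC(=O)OC)(O)COCc1ccc(OC)cc1 | intermediate
15 | methyl (5E,7Z,9R,11Z)‑9‑hydroxy‑9‑{[(4‑methoxyphenyl)methoxy]methyl}‑8‑(tributylstannyl)heptadeca‑5,7,11‑trienoate | CCCCC/C=C\C[C@@](/C(=C/C=C/CCCC(=O)OC)[Sn](CCCC)(CCCC)CCCC)(O)COCc1ccc(OC)cc1 | intermediate
16 | methyl (5E,7Z,9R,11Z)‑9‑acetoxy‑9‑{[(4‑methoxyphenyl)methoxy]methyl}‑8‑(tributylstannyl)heptadeca‑5,7,11‑trienoate | CCCCC/C=C\C[C@@](/C(=C/C=C/CCCC(=O)OC)[Sn](CCCC)(CCCC)CCCC)(OC(C)=O)COCc1ccc(OC)cc1 | intermediate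
17 | methyl (5E,7Z,9R,11Z)‑9‑acetoxy‑9‑(hydroxymethyl)‑8‑(tributylstannyl)heptadeca‑5,7,11‑trienoate | CCCCC/C=C\C[C@@](/C(=C/C=C/CCCC(=O)OC)[Sn](CCCC)(CCCC)CCCC)(OC(C)=O)CO | intermediate
18 | methyl (5E,7Z,9R,11Z)‑9‑acetoxy‑9‑formyl‑8‑(tributylstannyl)heptadeca‑5,7,11‑trienoate | CCCCC/C=C\C[C@@](/C(=C/C=C/CCCC(=O)OC)[Sn](CCCC)(CCCC)CCCC)(OC(C)=O)C=O | intermediate
19 | ethyl bromo(diethoxyphosphoryl)acetate | CCOC(=O)C(Br)P(=O)(OCC)OCC | starting material
20 | bromo(diethoxyphosphoryl)acetic acid | OC(=O)C(Br)P(=O)(OCC)OCC | intermediate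
21 | bromo(diethoxyphosphoryl)acetyl chloride | ClC(=O)C(Br)P(=O)(OCC)OCC | intermediate
22 | methyl (5E,7Z,9S,11Z)‑9‑acetoxy‑8‑[2‑bromo‑2‑(diethoxyphosphoryl)acetyl]‑9‑formylheptadeca‑5,7,11‑trienoate (both CHBr epimers) | CCCCC/C=C\C[C@@](/C(=C/C=C/CCCC(=O)OC)C(=O)C(Br)P(=O)(OCC)OCC)(OC(C)=O)C=O | intermediate
23 | methyl (5E,7Z,12R,14Z)‑12‑acetoxy‑10‑bromo‑9‑oxoprosta‑5,7,10,14‑tetraen‑1‑oate, i.e. methyl (5E,7Z)‑7‑{(2R)‑2‑acetoxy‑4‑bromo‑2‑[(2Z)‑oct‑2‑en‑1‑yl]‑5‑oxocyclopent‑3‑en‑1‑ylidene}hept‑5‑enoate | CCCCC/C=C\C[C@@]1(OC(C)=O)C=C(Br)C(=O)/C1=C\C=C\CCCC(=O)OC | target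

**Count and risks**

Total steps: 15. Longest linear sequence: 12 (steps 1–6, 8–12, 15).

Step 15. Transmetalation at the hindered, α‑branched alkenyltin centre may be slow, so that protodestannylation or palladium insertion into the C–Br bond competes, and the acid chloride may be lost as a ketene once base is present. The fallback builds C8–C9 stepwise by a nickel/chromium‑mediated addition to an aldehyde. It sets out from 16: iododestannylation (I2, CH2Cl2, −78 °C) should give, with retention, methyl (5E,7Z,9R,11Z)‑9‑acetoxy‑8‑iodo‑9‑{[(4‑methoxyphenyl)methoxy]methyl}heptadeca‑5,7,11‑trienoate F1. Nozaki–Hiyama–Kishi coupling (CrCl2, NiCl2 cat., DMSO) with diethyl (2‑oxoethyl)phosphonate should give the hydroxy phosphonate methyl (5E,7E,9S,11Z)‑9‑acetoxy‑8‑[2‑(diethoxyphosphoryl)‑1‑hydroxyethyl]‑9‑{[(4‑methoxyphenyl)methoxy]methyl}heptadeca‑5,7,11‑trienoate F2. Dess–Martin oxidation should give the keto phosphonate methyl (5E,7Z,9S,11Z)‑9‑acetoxy‑8‑[2‑(diethoxyphosphoryl)acetyl]‑9‑{[(4‑methoxyphenyl)methoxy]methyl}heptadeca‑5,7,11‑trienoate F3, and NaH then N‑bromosuccinimide at −78 °C its bromo derivative methyl (5E,7Z,9S,11Z)‑9‑acetoxy‑8‑[2‑bromo‑2‑(diethoxyphosphoryl)acetyl]‑9‑{[(4‑methoxyphenyl)methoxy]methyl}heptadeca‑5,7,11‑trienoate F4. DDQ should free the alcohol methyl (5E,7Z,9S,11Z)‑9‑acetoxy‑8‑[2‑bromo‑2‑(diethoxyphosphoryl)acetyl]‑9‑(hydroxymethyl)heptadeca‑5,7,11‑trienoate F5, and Dess–Martin oxidation then gives 22, which is closed with LiCl/i‑Pr2NEt and so comes back to the route at 23.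

Step 9. Regiocontrol may erode, with tin delivered to C7, and the conjugated alkene may compete for the ruthenium catalyst or give partial cis addition. The fallback fixes the geometry by a cis double stannylation instead. It sets out from 10: Pd(PPh3)4‑catalysed addition of hexabutylditin (THF, 60 °C) should give (1Z,3R,5Z)‑3‑{[(4‑methoxyphenyl)methoxy]methyl}‑1,2‑bis(tributylstannyl)undeca‑1,5‑dien‑3‑ol F6. Site‑selective Stille coupling of its unhindered terminal C–Sn bond with 13 (Pd2(dba)3, AsPh3, CuI, NMP, rt) should then give 15, where it rejoins the route.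

Step 11. The acetyl group may migrate from the tertiary oxygen to the liberated primary hydroxyl, and DDQ may oxidatively remove tin from the dienylstannane. The fallback changes the order so that no primary alcohol ever sits next to the acetate and DDQ never meets the stannane. It sets out from 14: DDQ should give the diol methyl (5E,9S,11Z)‑9‑hydroxy‑9‑(hydroxymethyl)heptadeca‑5,11‑dien‑7‑ynoate F7. Trans‑hydrostannation as in step 9 should give methyl (5E,7Z,9R,11Z)‑9‑hydroxy‑9‑(hydroxymethyl)‑8‑(tributylstannyl)heptadeca‑5,7,11‑trienoate F8, and Parikh–Doering oxidation of the primary alcohol the hydroxy aldehyde methyl (5E,7Z,9R,11Z)‑9‑formyl‑9‑hydroxy‑8‑(tributylstannyl)heptadeca‑5,7,11‑trienoate F9. Acetylation (Ac2O, DMAP) then returns to the route at 18.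

**Further compounds**

F1 | step 15 | methyl (5E,7Z,9R,11Z)‑9‑acetoxy‑8‑iodo‑9‑{[(4‑methoxyphenyl)methoxy]methyl}heptadeca‑5,7,11‑trienoate | CCCCC/C=C\C[C@@](/C(I)=C/C=C/CCCC(=O)OC)(OC(C)=O)COCc1ccc(OC)cc1
F2 | step 15 | methyl (5E,7E,9S,11Z)‑9‑acetoxy‑8‑[2‑(diethoxyphosphoryl)‑1‑hydroxyethyl]‑9‑{[(4‑methoxyphenyl)methoxy]methyl}heptadeca‑5,7,11‑trienoate | CCCCC/C=C\C[C@@](/C(=C/C=C/CCCC(=O)OC)C(O)CP(=O)(OCC)OCC)(OC(C)=O)COCc1ccc(OC)cc1
F3 | step 15 | methyl (5E,7Z,9S,11Z)‑9‑acetoxy‑8‑[2‑(diethoxyphosphoryl)acetyl]‑9‑{[(4‑methoxyphenyl)methoxy]methyl}heptadeca‑5,7,11‑trienoate | CCCCC/C=C\C[C@@](/C(=C/C=C/CCCC(=O)OC)C(=O)CP(=O)(OCC)OCC)(OC(C)=O)COCc1ccc(OC)cc1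
F4 | step 15 | methyl (5E,7Z,9S,11Z)‑9‑acetoxy‑8‑[2‑bromo‑2‑(diethoxyphosphoryl)acetyl]‑9‑{[(4‑methoxyphenyl)methoxy]methyl}heptadeca‑5,7,11‑trienoate | CCCCC/C=C\C[C@@](/C(=C/C=C/CCCC(=O)OC)C(=O)C(Br)P(=O)(OCC)OCC)(OC(C)=O)COCc1ccc(OC)cc1
F5 | step 15 | methyl (5E,7Z,9S,11Z)‑9‑acetoxy‑8‑[2‑bromo‑2‑(diethoxyphosphoryl)acetyl]‑9‑(hydroxymethyl)heptadeca‑5,7,11‑trienoate | CCCCC/C=C\C[C@@](/C(=C/C=C/CCCC(=O)OC)C(=O)C(Br)P(=O)(OCC)OCC)(OC(C)=O)CO
F6 | step 9 | (1Z,3R,5Z)‑3‑{[(4‑methoxyphenyl)methoxy]methyl}‑1,2‑bis(tributylstannyl)undeca‑1,5‑dien‑3‑ol | CCCCC/C=C\C[C@@](/C(=C/[Sn](CCCC)(CCCC)CCCC)[Sn](CCCC)(CCCC)CCCC)(O)COCc1ccc(OC)cc1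
F7 | step 11 | methyl (5E,9S,11Z)‑9‑hydroxy‑9‑(hydroxymethyl)heptadeca‑5,11‑dien‑7‑ynoate | CCCCC/C=C\C[C@@](C#C/C=C/CCCC(=O)OC)(O)CO
F8 | step 11 | methyl (5E,7Z,9R,11Z)‑9‑hydroxy‑9‑(hydroxymethyl)‑8‑(tributylstannyl)heptadeca‑5,7,11‑trienoate | CCCCC/C=C\C[C@@](/C(=C/C=C/CCCC(=O)OC)[Sn](CCCC)(CCCC)CCCC)(O)CO
F9 | step 11 | methyl (5E,7Z,9R,11Z)‑9‑formyl‑9‑hydroxy‑8‑(tributylstannyl)heptadeca‑5,7,11‑trienoate | CCCCC/C=C\C[C@@](/C(=C/C=C/CCCC(=O)OC)[Sn](CCCC)(CCCC)CCCC)(O)C=O
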